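The side chain is assembled by a nickel-electrocatalytic decarboxylative alkenylation (C7′–C8′), attached to a bought benzoate, and the lactone is closed last.

- Retrosynthetic cuts, in order: the lactone (acyl C1–O2 bond and the C3–C3a bond, i.e. a formyl carbon ortho to the C4 phenol), the aryl C5–O–C1′ ether, then C7′–C8′ of the side chain.
- Enabling feature: C7′ is the methyl-bearing sp2 carbon of the trisubstituted C6′=C7′ alkene, and C8′ is an unbranched CH2 whose nearest heteroatom (the C11′ acetate) is three carbons away. C7′ can therefore be a geometrically fixed alkenyl iodide and C8′ a primary radical released from a carboxylic acid with loss of CO2.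
- Forward: tail acid to its N-acyloxyphthalimide; geranyl acetate to a C8 alkenyl iodide; electrochemical coupling of the two to the C15 chain; allylic bromide; O-alkylation of methyl 3,4-dihydroxy-5-methoxybenzoate at the 4-OH; ortho-formylation; reduction, which closes the five-membered lactone ring last (the benzene ring is bought).
- Geometry: there is no stereocentre. 2′E comes from geranyl acetate; 6′E comes from syn-hydrozirconation/iodinolysis of a 2-alkyne and is retained in the coupling. The ring pattern follows from para-selective O-alkylation and ortho-only formylation.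

Key step: step 9

Remark: side-chain carbons are numbered C1′ (OCH2) to C12′, C11′ carrying the acetate. The three starting materials (2-methylhex-5-en-2-ol, geranyl acetate, methyl 3,4-dihydroxy-5-methoxybenzoate) and all reagents are taken as commercial.

**Step 1**
Reactants: 1 2-methylhex-5-en-2-ol
Product: 2 2-methylhex-5-en-2-yl acetate
Conditions: Ac2O, Et3N, DMAP (cat.), CH2Cl2, 40 °C
Reagents that add atoms: acetic anhydride, CC(=O)OC(C)=O
Why: DMAP-catalysed acyl transfer (Steglich-type, through the N-acetylpyridinium ion) should acetylate the hindered tertiary alcohol without touching the terminal alkene.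

**Step 2**
Reactants: 2 2-methylhex-5-en-2-yl acetate
Product: 4 6-hydroxy-2-methylhexan-2-yl acetate, via alkylborane 3 (not isolated)
Conditions: 9-BBN, THF, 0 °C to rt; then NaBO3·4H2O, H2O, rt
Reagents that add atoms: 9-borabicyclo[3.3.1]nonane, B1C2CCCC1CCC2 (boron unit of 3); sodium perborate, [Na+].[Na+].O[B-]1(O)OO[B-](O)(O)OO1 (hydroxyl oxygen of 4)
Why: Anti-Markovnikov hydroboration of the monosubstituted alkene followed by perborate oxidation with retention should give the primary alcohol, the near-neutral oxidant sparing the tertiary acetate.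

**Step 3**
Reactants: 4 6-hydroxy-2-methylhexan-2-yl acetate
Product: 5 5-acetoxy-5-methylhexanoic acid
Conditions: TEMPO (cat.), PhI(OAc)2, MeCN/H2O, rt
Reagents that add atoms: water, O
Why: Oxoammonium-mediated oxidation (TEMPO with PhI(OAc)2 as terminal oxidant) should take the primary alcohol through the aldehyde hydrate to the acid under conditions that leave the tertiary acetate alone.

**Step 4**
Reactants: 5 5-acetoxy-5-methylhexanoic acid
Product: 6 1,3-dioxoisoindolin-2-yl 5-acetoxy-5-methylhexanoate
Conditions: N-hydroxyphthalimide, DIC, DMAP (cat.), CH2Cl2, rt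
Reagents that add atoms: N-hydroxyphthalimide, O=C1c2ccccc2C(=O)N1O
Why: Carbodiimide-mediated (Steglich) esterification should give the redox-active N-acyloxyphthalimide, a storable precursor of the primary radical.

**Step 5**
Reactants: 7 geranyl acetate [(2E)-3,7-dimethylocta-2,6-dien-1-yl acetate]
Product: 9 (2E)-3-methyl-6-oxohex-2-en-1-yl acetate, via epoxide 8 (not isolated)
Conditions: mCPBA, CH2Cl2, 0 °C; then H5IO6, THF/H2O, 0 °C to rt
Reagents that add atoms: mCPBA, O=C(OO)c1cccc(Cl)c1
Why: Prilezhaev epoxidation should pick the electron-rich C6=C7 alkene over the C2=C3 alkene deactivated by the allylic acetoxy group, and periodic acid should then open the epoxide and cleave the glycol (Malaprade reaction) to the aldehyde with the 2E alkene untouched.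

**Step 6**
Reactants: 9 (2E)-3-methyl-6-oxohex-2-en-1-yl acetate
Product: 11 (2E)-3-methylhept-2-en-6-yn-1-ol, via alkynyl acetate 10 (not isolated)
Conditions: dimethyl (1-diazo-2-oxopropyl)phosphonate, K2CO3, MeOH, 0 °C to rt
Reagents that add atoms: dimethyl (1-diazo-2-oxopropyl)phosphonate, COP(=O)(OC)C(=[N+]=[N-])C(C)=O
Why: Seyferth–Gilbert homologation in the Ohira–Bestmann variant should convert the enolisable aldehyde into the terminal alkyne, and the same K2CO3/MeOH medium should remove the allylic acetate by transesterification.

**Step 7**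
Reactants: 11 (2E)-3-methylhept-2-en-6-yn-1-ol
Product: 13 (2E)-3-methyloct-2-en-6-yn-1-ol, via dilithio salt 12 (not isolated)
Conditions: n-BuLi (2.1 equiv), THF, −78 to 0 °C; then MeI (1.05 equiv), 0 °C to rt; H2O
Reagents that add atoms: n-butyllithium, [Li]CCCC (lithium of 12); iodomethane, CI
Why: Alkylation of the alkoxide–acetylide dianion should occur at carbon only, because the lithium acetylide is by far the stronger nucleophile toward MeI in THF than the lithium alkoxide.

**Step 8**
Reactants: 13 (2E)-3-methyloct-2-en-6-yn-1-ol
Product: 15 (2E,6E)-7-iodo-3-methylocta-2,6-dien-1-ol, via alkenylzirconocene 14 (not isolated)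
Conditions: Cp2Zr(H)Cl (3 equiv), THF, 50 °C; then I2, THF, 0 °C
Reagents that add atoms: Cp2Zr(H)Cl, [H][Zr](Cl)(C1C=CC=C1)C1C=CC=C1 (zirconium of 14); iodine, II
Why: syn-Hydrozirconation of the 2-alkyne (one equivalent of hydride is consumed by the hydroxyl) should, under equilibrating conditions with excess hydride, place zirconium on the less hindered methyl-bearing carbon C7, and iodinolysis with retention should give the 6E iodide, the trisubstituted C2=C3 alkene being too hindered to react.

**Step 9**
Reactants: 15 (2E,6E)-7-iodo-3-methylocta-2,6-dien-1-ol; 6 1,3-dioxoisoindolin-2-yl 5-acetoxy-5-methylhexanoate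
Product: 16 (6E,10E)-12-hydroxy-2,6,10-trimethyldodeca-6,10-dien-2-yl acetate
Conditions: NiCl2·6H2O (10 mol %), 2,2'-bipyridine, AgNO3 (0.3 equiv), LiCl, DMF, Mg anode, RVC cathode, undivided cell, constant current, rt; 6 in excess
Reagents that add atoms: none
Why: Cathodic reduction of the 2,2'-bipyridine nickel complex gives low-valent nickel, which inserts into the C7′–I bond of 15 with retention, while single-electron reduction of the phthalimide ester 6 releases phthalimide anion and CO2 and leaves the primary radical at C8′; this radical is captured by the alkenyl divalent nickel species and the resulting trivalent alkenyl(alkyl)nickel complex forms the C7′–C8′ bond by reductive elimination, the magnesium anode supplying the electrons. The closest known reaction type is the nickel-electrocatalytic decarboxylative alkenylation of redox-active esters with alkenyl iodides on a silver-coated cathode, a method established for polyprenyl chains. No ring is closed and no stereocentre is formed; the 6′E geometry is set in 15 and should be kept because oxidative addition and reductive elimination at C7′ are stereoretentive and the alkene carbon never becomes a radical. The step needs cross-coupling to win over dimerisation of either partner and over reduction of C–I to C–H, which the silver layer deposited in situ on the cathode and the excess of 6 are expected to secure. In the substrates the acetate is δ to the radical centre and cannot be lost by β-scission, and the C1′ hydroxyl is a poor leaving group, so nickel should not ionise the allylic C–O bond.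

**Step 10**
Reactants: 16 (6E,10E)-12-hydroxy-2,6,10-trimethyldodeca-6,10-dien-2-yl acetate
Product: 17 (6E,10E)-12-bromo-2,6,10-trimethyldodeca-6,10-dien-2-yl acetate
Conditions: CBr4, PPh3, CH2Cl2, 0 °C
Reagents that add atoms: carbon tetrabromide, BrC(Br)(Br)Br
Why: The Appel reaction should convert the primary allylic alcohol into the bromide by SN2 displacement of the alkoxyphosphonium ion under neutral conditions, without allylic transposition or loss of the tertiary acetate.

**Step 11**
Reactants: 17 (6E,10E)-12-bromo-2,6,10-trimethyldodeca-6,10-dien-2-yl acetate; 18 methyl 3,4-dihydroxy-5-methoxybenzoate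
Product: 19 methyl 4-{[(2E,6E)-11-acetoxy-3,7,11-trimethyldodeca-2,6-dien-1-yl]oxy}-3-hydroxy-5-methoxybenzoate
Conditions: KHCO3, DMF, rt to 40 °C; 18 in excess
Reagents that add atoms: none
Why: Williamson etherification should occur at the 4-OH, because this hydroxyl is para to the ester and the more acidic one, so that the weak base forms its phenoxide selectively and the excess of 18 suppresses double alkylation.

**Step 12**
Reactants: 19 methyl 4-{[(2E,6E)-11-acetoxy-3,7,11-trimethyldodeca-2,6-dien-1-yl]oxy}-3-hydroxy-5-methoxybenzoate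
Product: 20 methyl 4-{[(2E,6E)-11-acetoxy-3,7,11-trimethyldodeca-2,6-dien-1-yl]oxy}-2-formyl-3-hydroxy-5-methoxybenzoate
Conditions: MgCl2, Et3N, (CH2O)n, MeCN, 75 °C
Reagents that add atoms: paraformaldehyde (reacts as formaldehyde), C=O
Why: Magnesium-phenoxide-directed ortho-formylation (Casnati–Skattebøl reaction) delivers formaldehyde within a chelate only to a position ortho to the phenol, and C2 is the only free one because C4 carries the ether, so the formyl carbon should enter between the hydroxyl and the ester.

**Step 13**
Reactants: 20 methyl 4-{[(2E,6E)-11-acetoxy-3,7,11-trimethyldodeca-2,6-dien-1-yl]oxy}-2-formyl-3-hydroxy-5-methoxybenzoate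
Product: 22 farnesylemefuranone F, via hydroxymethyl ester 21 (not isolated)
Conditions: NaBH4, MeOH/THF, 0 °C; then AcOH to pH 5, rt
Reagents that add atoms: none
Why: Chemoselective borohydride reduction of the aldehyde should give the benzylic alcohol, which closes the five-membered lactone ring by 5-exo-trig attack on the neighbouring methyl ester with loss of methanol, the tertiary acetate and both alkenes being inert.

**Compound list**

1 | 2-methylhex-5-en-2-ol | C=CCCC(C)(C)O | starting material
2 | 2-methylhex-5-en-2-yl acetate | C=CCCC(C)(C)OC(C)=O | intermediate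
3 | 6-(9-borabicyclo[3.3.1]nonan-9-yl)-2-methylhexan-2-yl acetate | CC(=O)OC(C)(C)CCCCB1C2CCCC1CCC2 | intermediate (not isolated)
4 | 6-hydroxy-2-methylhexan-2-yl acetate | CC(=O)OC(C)(C)CCCCO | intermediate
5 | 5-acetoxy-5-methylhexanoic acid | CC(=O)OC(C)(C)CCCC(=O)O | intermediate
6 | 1,3-dioxoisoindolin-2-yl 5-acetoxy-5-methylhexanoate | CC(=O)OC(C)(C)CCCC(=O)ON1C(=O)c2ccccc2C1=O | intermediate
7 | geranyl acetate [(2E)-3,7-dimethylocta-2,6-dien-1-yl acetate] | CC(=O)OC/C=C(\C)CCC=C(C)C | starting material
8 | (2E)-5-(3,3-dimethyloxiran-2-yl)-3-methylpent-2-en-1-yl acetate (racemic) | CC(=O)OC/C=C(\C)CCC1OC1(C)C | intermediate (not isolated)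
9 | (2E)-3-methyl-6-oxohex-2-en-1-yl acetate | CC(=O)OC/C=C(\C)CCC=O | intermediate
10 | (2E)-3-methylhept-2-en-6-yn-1-yl acetate | CC(=O)OC/C=C(\C)CCC#C | intermediate (not isolated)
11 | (2E)-3-methylhept-2-en-6-yn-1-ol | OC/C=C(\C)CCC#C | intermediate
12 | dilithium salt of 11 (lithium alkoxide and lithium acetylide) | [Li]OC/C=C(\C)CCC#C[Li] | intermediate (not isolated)
13 | (2E)-3-methyloct-2-en-6-yn-1-ol | OC/C=C(\C)CCC#CC | intermediate
14 | (2E,6E)-3-methylocta-2,6-diene zirconated at C7 (Cp2ZrCl) and bound through the C1 oxygen to a second Cp2ZrCl unit | Cl[Zr](C1C=CC=C1)(C1C=CC=C1)OC/C=C(\C)CC/C=C(\C)[Zr](Cl)(C1C=CC=C1)C1C=CC=C1 | intermediate (not isolated)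
15 | (2E,6E)-7-iodo-3-methylocta-2,6-dien-1-ol | OC/C=C(\C)CC/C=C(\C)I | intermediate
16 | (6E,10E)-12-hydroxy-2,6,10-trimethyldodeca-6,10-dien-2-yl acetate | OC/C=C(\C)CC/C=C(\C)CCCC(C)(C)OC(C)=O | intermediate
17 | (6E,10E)-12-bromo-2,6,10-trimethyldodeca-6,10-dien-2-yl acetate | BrC/C=C(\C)CC/C=C(\C)CCCC(C)(C)OC(C)=O | intermediate
18 | methyl 3,4-dihydroxy-5-methoxybenzoate | COC(=O)c1cc(O)c(O)c(OC)c1 | starting material
19 | methyl 4-{[(2E,6E)-11-acetoxy-3,7,11-trimethyldodeca-2,6-dien-1-yl]oxy}-3-hydroxy-5-methoxybenzoate | COC(=O)c1cc(O)c(OC/C=C(\C)CC/C=C(\C)CCCC(C)(C)OC(C)=O)c(OC)c1 | intermediate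
20 | methyl 4-{[(2E,6E)-11-acetoxy-3,7,11-trimethyldodeca-2,6-dien-1-yl]oxy}-2-formyl-3-hydroxy-5-methoxybenzoate | COC(=O)c1cc(OC)c(OC/C=C(\C)CC/C=C(\C)CCCC(C)(C)OC(C)=O)c(O)c1C=O | intermediate
21 | methyl 4-{[(2E,6E)-11-acetoxy-3,7,11-trimethyldodeca-2,6-dien-1-yl]oxy}-3-hydroxy-2-(hydroxymethyl)-5-methoxybenzoate | COC(=O)c1cc(OC)c(OC/C=C(\C)CC/C=C(\C)CCCC(C)(C)OC(C)=O)c(O)c1CO | intermediate (not isolated)
22 | farnesylemefuranone F [(6E,10E)-12-[(4-hydroxy-6-methoxy-1-oxo-1,3-dihydro-2-benzofuran-5-yl)oxy]-2,6,10-trimethyldodeca-6,10-dien-2-yl acetate] | COc1cc2c(c(O)c1OC/C=C(\C)CC/C=C(\C)CCCC(C)(C)OC(C)=O)COC2=O | target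

**Step count and risks**

Total steps: 13. Longest linear sequence: 9 steps (steps 5 to 13, from geranyl acetate 7). The tail (steps 1 to 4) joins at step 9 and benzoate 18 at step 11.

Steps most likely to fail:

1. Step 9. Reduction of the C7′–I bond to C–H, dimerisation of the C8′ radical, or acylation of the free C1′ hydroxyl by the activated ester may outrun cross-coupling. The fallback replaces the radical pathway by a two-electron B-alkyl Suzuki–Miyaura coupling; it sets out from iodide 15 and comes back to the route at 16. Commercial 2-methylpent-4-en-2-ol F1 should be acetylated (Ac2O, Et3N, DMAP, CH2Cl2) to 2-methylpent-4-en-2-yl acetate F2. Anti-Markovnikov hydroboration with 9-BBN in THF should give 5-(9-borabicyclo[3.3.1]nonan-9-yl)-2-methylpentan-2-yl acetate F3. This solution, coupled with 15 (PdCl2(dppf), AsPh3, Cs2CO3, DMF/THF/H2O, rt), should deliver 16 with retention of the 6′E geometry and tolerance of the free hydroxyl.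

2. Step 12. Electrophilic attack at C2, flanked by the phenoxide and the ester on a ring deactivated by that ester, may be too slow, so that prolonged heating degrades the chain or the hydroxymethyl stage condenses further. The fallback uses boronic-acid-templated ortho-hydroxymethylation, which needs no oxidation and no hydride; it sets out from 19 and comes back at 21, which lactonises to 22 as in step 13. Heating 19 with PhB(OH)2 and paraformaldehyde (EtCO2H cat., toluene, reflux, removal of water) should give benzodioxaborine F4 by intramolecular delivery of formaldehyde to C2 from the aryl borate. Exchange with propane-1,3-diol (THF, rt) should then release 21.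

3. Step 11. Loss of site selectivity between the two phenols, double alkylation, or decomposition of the allylic bromide before it is consumed may occur. The fallback fixes the site by the starting material, with iodine as a masked hydroxyl; it sets out from bromide 17 and comes back at 19. Commercial methyl 4-hydroxy-3-iodo-5-methoxybenzoate F5 has a single phenol, so alkylation with 17 (K2CO3, DMF, rt) can only give aryl ether iodide F6. Iodine–magnesium exchange (i-PrMgCl·LiCl, THF, −40 °C, ester and acetate tolerated at this temperature) should give arylmagnesium chloride F7. Trapping with B(OMe)3 should give dimethyl arylboronate F8, and oxidation (NaBO3·4H2O, THF/H2O, rt) should unmask the 3-OH and deliver 19.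

**Further compounds**

F1 | step 9 | 2-methylpent-4-en-2-ol | C=CCC(C)(C)O
F2 | step 9 | 2-methylpent-4-en-2-yl acetate | C=CCC(C)(C)OC(C)=O
F3 | step 9 | 5-(9-borabicyclo[3.3.1]nonan-9-yl)-2-methylpentan-2-yl acetate | CC(=O)OC(C)(C)CCCB1C2CCCC1CCC2
F4 | step 12 | methyl 8-{[(2E,6E)-11-acetoxy-3,7,11-trimethyldodeca-2,6-dien-1-yl]oxy}-7-methoxy-2-phenyl-4H-1,3,2-benzodioxaborine-5-carboxylate | COC(=O)c1cc(OC)c(OC/C=C(\C)CC/C=C(\C)CCCC(C)(C)OC(C)=O)c2OB(c3ccccc3)OCc12
F5 | step 11 | methyl 4-hydroxy-3-iodo-5-methoxybenzoate | COC(=O)c1cc(I)c(O)c(OC)c1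
F6 | step 11 | methyl 4-{[(2E,6E)-11-acetoxy-3,7,11-trimethyldodeca-2,6-dien-1-yl]oxy}-3-iodo-5-methoxybenzoate | COC(=O)c1cc(I)c(OC/C=C(\C)CC/C=C(\C)CCCC(C)(C)OC(C)=O)c(OC)c1
F7 | step 11 | {2-{[(2E,6E)-11-acetoxy-3,7,11-trimethyldodeca-2,6-dien-1-yl]oxy}-3-methoxy-5-(methoxycarbonyl)phenyl}magnesium chloride | COC(=O)c1cc([Mg]Cl)c(OC/C=C(\C)CC/C=C(\C)CCCC(C)(C)OC(C)=O)c(OC)c1
F8 | step 11 | dimethyl {2-{[(2E,6E)-11-acetoxy-3,7,11-trimethyldodeca-2,6-dien-1-yl]oxy}-3-methoxy-5-(methoxycarbonyl)phenyl}boronate | COC(=O)c1cc(B(OC)OC)c(OC/C=C(\C)CC/C=C(\C)CCCC(C)(C)OC(C)=O)c(OC)c1
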